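E, the limiting reagent of the epsilon flask, holds less there, 0.360 M, than J, 0.720 M, so you should count each run as the share of its E charge that has become Q.

| flask | E | J | Q | time |
|---|---|---|---|---|
| alpha | 0.120 M | 0.240 M |  |  |
| delta | 0.120 M | 0.240 M | 0.0600 M |  |
| theta | 0.180 M | 0.240 M |  |  |
| eta | 0.120 M | 0.360 M |  |  |
| epsilon | 0.360 M | 0.720 M |  | 13 min |

- alpha run (time / min: [Q] / M): 0.52: 0.0034; 0.89: 0.0058; 1.5: 0.0081; 2.6: 0.0139; 4.4: 0.0225; 7.6: 0.0359; 13: 0.0530
- delta run (time / min: [Q] / M): 0.52: 0.0634; 0.89: 0.0656; 1.5: 0.0687; 2.6: 0.0730; 4.4: 0.0825; 7.6: 0.0962; 13: 0.1131
- theta run (time / min: [Q] / M): 0.52: 0.0031; 0.89: 0.0068; 1.5: 0.0101; 2.6: 0.0196; 4.4: 0.0307; 7.6: 0.0492; 13: 0.0742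
- eta run (time / min: [Q] / M): 0.52: 0.0031; 0.89: 0.0059; 1.5: 0.0099; 2.6: 0.0168; 4.4: 0.0257; 7.6: 0.0401; 13: 0.0593

(standard deviation of a reading: 6 × 10⁻⁴ M)

- reaction order in [J] at the outset, round the charge of the alpha run, defined at two percent of the E turned into Q
- reaction order in [E] at the outset, round the charge of the alpha run, defined at two percent of the E turned into Q (one fixed amount of Q, the same in the runs compared)
- Q in the epsilon run at 13 min, as a share of the E charged
- which of these the readings show (the product decays / the two partners rest in a complex / the substrate pairs with itself / nothing beyond the main steps)

- Overall: E + J -> Q.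
- Constant volume, constant temperature.
- A reading of a species includes what of it is bound.
- "The second partner" is J.
- An order is taken over about fifteen percent of the charge, up and down.

At 13 min the alpha run has turned 44.2% of its E. The theta run, with E raised by a factor 1.50, has turned 41.2%, and the eta run, with J raised by a factor 1.50, has turned 49.4%. The delta run, with Q added, gained 0.05310 M against 0.0530 M in the alpha run, so the readings show no decay of Q.

Now turn the question round and ask what the main steps alone, with a rate proportional to E times J, would have to show. Early on, the eta run would then stand a factor 1.50 above the alpha run. At 4.4 min the readings give a ratio of 1.14, well short of that. E pairing with itself would leave the order in J near one, so this low reading points me to E and J sitting in a complex, the resting state.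

To measure the distance, define the charge exponent: the power to which a common factor on E and J is raised to give the factor on the share turned at a fixed time. It is the sum of two slopes, −0.170 for E and 0.277 for J, so it reads 0.107. Early in a flask of main steps alone it would be one. The epsilon flask carries the alpha charge times 3.00, and an exponent of one would ask for 132% of the E, more than the whole charge. My exponent gives 49.7% instead, and I commit to that, though it assumes the exponent holds across the whole factor.

The forecast gives 0.38 in J, 0.88 in E, 51.3% and "the two partners rest in a complex", reasoning that “A low order in J as well as in E points to E and J resting in a complex”.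

The epsilon flask gives 53.5%. At the outset, round the charge of the alpha run, the orders are 0.48 in J and 0.87 in E, and the answer is that the two partners rest in a complex.

    E + J → Q (0.7500 M⁻¹ min⁻¹)
    E + J → X (0.05046 M⁻¹ min⁻¹)
    E + J ⇌ EJ, settled at all times (9.850 M⁻¹)

A fit with the main steps alone gives 72.5% for this flask. Set against the alpha share, the flask's value corresponds to a charge exponent of 0.174, where mine was 0.107, and the fit's value to 0.452. The delta run has the alpha charge, so its factor on the share is 1.00. The Q made in the delta run comes to half of the charge at 15.6 min, and the Q made in the alpha run at 15.6 min.

The readings were computed for an exercise, noise included.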